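(The runs are calculated with made-up constants; the scatter is artificial.)

In a one-step world the left-handed substrate would fall with a single rate constant k, and the excess would climb on a fixed clock. This flask has a single-handed catalyst, and the question is how far that clock can be trusted.

the same everywhere: left-handed substrate 0.0050 M; right-handed substrate 0.0050 M; free catalyst 1 mol%

| charge | partner | remark | time |
|---|---|---|---|
| blue | 2 equiv | the very flask that is asked about, followed so far |  |
| flask | 2.00 equiv |  | 2.0 min |

blue run (percent of the left-handed substrate and right-handed substrate together charged)

| time / s | right-handed substrate / % | left-handed substrate / % |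
|---|---|---|
| 10.0 | 49.4 | 34.2 |
| 15.0 | 49.4 | 28.2 |
| 20.0 | 49.6 | 24.1 |
| 30.0 | 49.9 | 17.2 |
| 40.0 | 49.6 | 12.7 |

(each reading ± 0.3 percentage points)

- free catalyst is single-handed; left-handed substrate and right-handed substrate are mirror images of each other, charged as a racemate, each of them at the stated concentration
- candidate steps: free catalyst + left-handed substrate <-> catalyst intermediate A; free catalyst + right-handed substrate <-> catalyst intermediate B; partner + catalyst intermediate A -> free catalyst + left-handed product; partner + catalyst intermediate B -> free catalyst + right-handed product; 2 free catalyst -> spent catalyst; partner <-> dormant form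

- whether the excess of right-handed substrate over left-handed substrate among what is left of the two reaches 80% by 2.0 min (no / yes)
- the highest excess of right-handed substrate over left-handed substrate among what is left of the two up to 2.0 min

The right-handed substrate stands flat, at 49.6% at 40.0 s, so the excess (c(right-handed substrate) − c(left-handed substrate)) / (their sum) depends on the left-handed substrate. An excess of 80% allows 5.51% of it to remain, against 12.7% read at 40.0 s. This gives one handy number, the needed rate constant: the logarithm of that ratio divided by the time remaining, 0.0104 s⁻¹.

Two chemists argue over what the flask will supply. The first holds a steady, pseudo-first-order view: the last interval reads 0.0303 s⁻¹, about a third of which would suffice, and keeping it to 2.0 min leaves 1.12%, an excess of 95.6%.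

The second objects that k is fading: it reads 0.0350 s⁻¹ between 10.0 s and 20.0 s, higher than the last interval. She puts that fall back into the first answer and continues it in a straight line, which gives a mean of 0.0198 s⁻¹ for the remaining time. That leaves 2.60% and an excess of 90.0%, and I commit to her reckoning.

The forecast, nearer the steady side, says yes with a top of 93%: “still rising at 2 min, so the top is the 2.0 min value”.

    free catalyst + left-handed substrate ⇌ catalyst intermediate A (K = 1700 M⁻¹, k = 87000 M⁻¹ s⁻¹)
    free catalyst + right-handed substrate ⇌ catalyst intermediate B (K = 180 M⁻¹, k = 32000 M⁻¹ s⁻¹)
    partner + catalyst intermediate A → free catalyst + left-handed product (k = 490 M⁻¹ s⁻¹)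
    partner + catalyst intermediate B → free catalyst + right-handed product (k = 8.30 M⁻¹ s⁻¹)
    2 free catalyst → spent catalyst (k = 2800 M⁻¹ s⁻¹)
    partner ⇌ dormant form (K = 7.60, k = 0.0120 s⁻¹)

The flask's answer is yes: it reaches 80% at 1.62 min and tops out at 82.3%, lower than my reckoning. At 2.00 min, spent catalyst stands at 73.7% of the catalyst charged. From 40.0 s to 2.0 min the flask delivered a mean constant of 0.0121 s⁻¹, just above the needed 0.0104 s⁻¹. The steady view has its region early: between 0.200 min and 1.00 min the mean is 0.0274 s⁻¹. From 1.00 min to 2.00 min it is 0.00920 s⁻¹, below the needed 0.0104 s⁻¹.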